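**Retrosynthetic overview**

1. Target ⇐ its aryl bromide analogue (Br in place of the phenol OH) by a final C(aryl)–O coupling with hydroxide. The bromide is a phenol surrogate that cannot be oxidised in the ring-forming step, so no protecting group is used.
2. Tetrahydrofuran ring ⇐ (2R,3R)-2,3-dibenzylbutane-1,4-diol by dehydrogenative closure of the C7–O bond. C7 is the benzylic CH2 of the dimethoxyphenyl half (C8 its CH, C9 its CH2O); C7', C8', C9' are the same positions on the bromoaryl half. The oxygen is the C9' hydroxyl. This step chooses one of two benzylic sites and sets C7.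
3. Diol ⇐ trans-2,3-dibenzyl-γ-butyrolactone (LiAlH4) ⇐ (R)-β-(4-bromo-3-methoxybenzyl)-γ-butyrolactone + 3,4-dimethoxybenzyl bromide (enolate alkylation sets C8).
4. β-Benzyl lactone ⇐ Stobbe half-ester of 4-bromo-3-methoxybenzaldehyde and dimethyl succinate, by asymmetric hydrogenation (sets C8') and ester-selective reduction.
5. Ring order: the butyrolactone is made first and opened again; the tetrahydrofuran, the only non-aromatic ring of the target, is closed in the sixth of seven steps.

Assumption: 4-bromo-3-methoxybenzaldehyde and 3,4-dimethoxybenzyl bromide are taken as inexpensive catalogue chemicals, and the redox potentials quoted are approximate values for close analogues.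

**Route**

Step 1
Reactants: 1 4-bromo-3-methoxybenzaldehyde; 2 dimethyl succinate
Product: 3 (E)-4-(4-bromo-3-methoxyphenyl)-3-(methoxycarbonyl)but-3-enoic acid
Conditions: NaOMe (2.2 equiv), MeOH, reflux; then aq HCl
Reagents that add atoms: dimethyl succinate (compound 2), COC(=O)CCC(=O)OC
Why: Stobbe condensation: aldol addition of the succinate enolate, lactonisation to the paraconic ester and E1cB ring opening give the (E)-alkylidene half-ester with the two carboxyl groups already differentiated; no stereocentre is formed.

Step 2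
Reactants: 3 (E)-4-(4-bromo-3-methoxyphenyl)-3-(methoxycarbonyl)but-3-enoic acid
Product: 4 (R)-4-(4-bromo-3-methoxyphenyl)-3-(methoxycarbonyl)butanoic acid
Conditions: H2 (5 bar), [Rh(cod)((S,S)-Et-DuPhos)]BF4 (0.5 mol%), NaOMe (10 mol%), MeOH, 25 °C
Reagents that add atoms: none
Why: Rhodium-catalysed asymmetric hydrogenation of an itaconate-type half-ester: carboxylate and alkene chelate the cationic monovalent rhodium centre and H2 is delivered to one face, setting C8' as R (by the itaconate model the (S,S)-ligand should give the (R)-succinate; the sense is confirmed by the rotation of 6), while the aryl bromide is inert to this catalyst.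

Step 3
Reactants: 4 (R)-4-(4-bromo-3-methoxyphenyl)-3-(methoxycarbonyl)butanoic acid
Product: 6 (R)-4-(4-bromo-3-methoxybenzyl)dihydrofuran-2(3H)-one, via hydroxy acid 5 (not isolated)
Conditions: KOH (1.0 equiv), EtOH; CaCl2, NaBH4, EtOH, 0 °C to rt; then 3 M HCl, rt
Reagents that add atoms: none
Why: Chemoselective borohydride reduction: Ca(BH4)2 reduces the methyl ester but not the potassium carboxylate, and acidification lactonises hydroxy acid 5 to the β-benzyl-γ-butyrolactone without touching the stereocentre.

Step 4
Reactants: 6 (R)-4-(4-bromo-3-methoxybenzyl)dihydrofuran-2(3H)-one; 7 3,4-dimethoxybenzyl bromide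
Product: 8 (3R,4R)-4-(4-bromo-3-methoxybenzyl)-3-(3,4-dimethoxybenzyl)dihydrofuran-2(3H)-one
Conditions: LiN(SiMe3)2 (1.1 equiv), THF, −78 °C; then 7, DMPU, −78 to −30 °C
Reagents that add atoms: 3,4-dimethoxybenzyl bromide (compound 7), COc1ccc(CBr)cc1OC
Why: Lactone enolate alkylation (SN2): the benzyl bromide approaches the planar lithium enolate anti to the C4 substituent, giving the 3,4-trans lactone and setting C8 as R.

Step 5
Reactants: 8 (3R,4R)-4-(4-bromo-3-methoxybenzyl)-3-(3,4-dimethoxybenzyl)dihydrofuran-2(3H)-one
Product: 9 (2R,3R)-2-(4-bromo-3-methoxybenzyl)-3-(3,4-dimethoxybenzyl)butane-1,4-diol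
Conditions: LiAlH4, THF, 0 °C; then Na2SO4·10H2O
Reagents that add atoms: none
Why: Hydride reduction of the lactone to the 1,4-diol; reduction at 0 °C is fast enough that neither stereocentre epimerises and the aryl bromide is untouched.

Step 6
Reactants: 9 (2R,3R)-2-(4-bromo-3-methoxybenzyl)-3-(3,4-dimethoxybenzyl)butane-1,4-diol
Product: 10 [(2S,3R,4R)-4-(4-bromo-3-methoxybenzyl)-2-(3,4-dimethoxyphenyl)tetrahydrofuran-3-yl]methanol
Conditions: (4-BrC6H4)3N (10 mol%), 2,6-lutidine (2 equiv), nBu4NBF4 (0.1 M), MeCN/HFIP 9:1, undivided cell, graphite anode, Pt cathode, anode at +1.1 V vs SCE, 2.1 F/mol, 0 °C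
Reagents that add atoms: none
Why: Proposed new method: triarylamine-mediated anodic dehydrogenative cycloetherification, in which the electrogenerated aminium radical cation (about +1.1 V vs SCE) takes an electron from the dimethoxyphenyl ring (about +1.3 V, an uphill transfer pulled through by deprotonation) but not from the bromoanisole ring (above +1.8 V), 2,6-lutidine removes the C7 proton of the arene radical cation, the benzylic radical is oxidised at once to the methoxy-stabilised benzylic cation, and the C9' hydroxyl closes the five-membered ring (the C9 hydroxyl could only give an oxetane) anti to the C8 hydroxymethyl group so that the 2,3-trans (7S) ether is favoured kinetically and thermodynamically, while protons are reduced to H2 at the cathode; the closest known reaction types are DDQ-mediated oxidative benzylic C–H cyclisation onto tethered alcohols and triarylamine-mediated indirect anodic oxidation of alkoxybenzyl positions.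

Step 7
Reactants: 10 [(2S,3R,4R)-4-(4-bromo-3-methoxybenzyl)-2-(3,4-dimethoxyphenyl)tetrahydrofuran-3-yl]methanol
Product: 11 [(2S,3R,4R)-2-(3,4-dimethoxyphenyl)-4-(4-hydroxy-3-methoxybenzyl)tetrahydrofuran-3-yl]methanol
Conditions: Pd2(dba)3 (2 mol%), tBuXPhos (8 mol%), KOH (4 equiv), 1,4-dioxane/H2O 1:1, 100 °C; then dil. HCl to pH 6, 0 °C
Reagents that add atoms: potassium hydroxide, [K+].[OH-]
Why: Palladium-catalysed hydroxylation of an aryl bromide (Buchwald-type C–O coupling): oxidative addition to zerovalent palladium, bromide/hydroxide exchange and C–O reductive elimination from the bulky biarylphosphine complex give the phenoxide, with the primary alcohol outcompeted by hydroxide in the aqueous medium and no stereocentre involved.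

**Compound list**

1 | 4-bromo-3-methoxybenzaldehyde | COc1cc(C=O)ccc1Br | starting material
2 | dimethyl succinate | COC(=O)CCC(=O)OC | starting material
3 | (E)-4-(4-bromo-3-methoxyphenyl)-3-(methoxycarbonyl)but-3-enoic acid | COc1cc(/C=C(\CC(=O)O)C(=O)OC)ccc1Br | intermediate
4 | (R)-4-(4-bromo-3-methoxyphenyl)-3-(methoxycarbonyl)butanoic acid | COc1cc(C[C@@H](C(=O)OC)CC(=O)O)ccc1Br | intermediate
5 | (R)-4-(4-bromo-3-methoxyphenyl)-3-(hydroxymethyl)butanoic acid (not isolated) | COc1cc(C[C@@H](CO)CC(=O)O)ccc1Br | intermediate
6 | (R)-4-(4-bromo-3-methoxybenzyl)dihydrofuran-2(3H)-one | COc1cc(C[C@H]2COC(=O)C2)ccc1Br | intermediate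
7 | 3,4-dimethoxybenzyl bromide (4-(bromomethyl)-1,2-dimethoxybenzene) | COc1ccc(CBr)cc1OC | starting material
8 | (3R,4R)-4-(4-bromo-3-methoxybenzyl)-3-(3,4-dimethoxybenzyl)dihydrofuran-2(3H)-one (trans) | COc1cc(C[C@H]2COC(=O)[C@@H]2Cc3ccc(OC)c(OC)c3)ccc1Br | intermediate
9 | (2R,3R)-2-(4-bromo-3-methoxybenzyl)-3-(3,4-dimethoxybenzyl)butane-1,4-diol | COc1cc(C[C@@H](CO)[C@H](CO)Cc2ccc(OC)c(OC)c2)ccc1Br | intermediate
10 | [(2S,3R,4R)-4-(4-bromo-3-methoxybenzyl)-2-(3,4-dimethoxyphenyl)tetrahydrofuran-3-yl]methanol (2,3-trans, 3,4-cis) | COc1cc(C[C@H]2CO[C@H](c3ccc(OC)c(OC)c3)[C@H]2CO)ccc1Br | intermediate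
11 | [(2S,3R,4R)-2-(3,4-dimethoxyphenyl)-4-(4-hydroxy-3-methoxybenzyl)tetrahydrofuran-3-yl]methanol (2,3-trans, 3,4-cis) | COc1cc(C[C@H]2CO[C@H](c3ccc(OC)c(OC)c3)[C@H]2CO)ccc1O | target

**Summary**

Total step count: 7. Longest linear sequence: 7 steps (1 to 11). No protecting groups are used.

**Three steps most likely to fail**

Step 2 (asymmetric hydrogenation). The risk is an enantiomeric excess below the usual range for this bromo-substituted substrate, or for any Z isomer in 3. The fallback replaces asymmetric catalysis by classical resolution. It sets out from 3: hydrogenation with the achiral catalyst [Rh(cod)(dppb)]BF4 (H2, MeOH) gives racemic 4-(4-bromo-3-methoxyphenyl)-3-(methoxycarbonyl)butanoic acid F1. Crystallisation with 1-phenylethylamine (the enantiomer that precipitates the (R)-acid) from iPrOH/EtOAc, a method chosen by analogy with benzylsuccinic acid resolutions, gives the less soluble salt 1-phenylethylammonium (R)-4-(4-bromo-3-methoxyphenyl)-3-(methoxycarbonyl)butanoate F2, which is recrystallised to constant rotation. Dilute HCl/EtOAc releases the acid, and the route is rejoined at 4.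

Step 6 (proposed new step). The risks are:
- further oxidation of 10, which carries the same dimethoxyphenyl ring;
- loss of the C8 proton from the cation to give a styrene;
- Friedel–Crafts closure onto the bromoanisole ring;
- a minor C7 epimer.

The electrolysis is stopped near 90% conversion and kept buffered and cold. The fallback is known chemistry and brings in the C7 oxygen by an aldol reaction instead of C–H oxidation. It sets out from 6: LiN(SiMe3)2, THF, −78 °C, then 3,4-dimethoxybenzaldehyde gives the trans aldol adduct (3S,4R)-4-(4-bromo-3-methoxybenzyl)-3-[(3,4-dimethoxyphenyl)(hydroxy)methyl]dihydrofuran-2(3H)-one F3, with both carbinol epimers carried on together. LiAlH4, THF, 0 °C gives the triol (2R,3R)-2-(4-bromo-3-methoxybenzyl)-3-[(3,4-dimethoxyphenyl)(hydroxy)methyl]butane-1,4-diol F4. Camphorsulfonic acid (10 mol%), CH2Cl2, 0 °C ionises the benzylic alcohol of either epimer and the C9' hydroxyl closes the ring to the 2,3-trans ether. The route is rejoined at 10.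

Step 7 (hydroxylation). The risks are competing O-arylation of the primary alcohol or of the product phenoxide, protodebromination, and slow oxidative addition at the ortho-methoxy bromide. The fallback goes through a C–B bond and oxidises it. It sets out from 10: Pd(dppf)Cl2, B2pin2, KOAc, 1,4-dioxane, 90 °C gives the aryl boronate [(2S,3R,4R)-2-(3,4-dimethoxyphenyl)-4-[3-methoxy-4-(4,4,5,5-tetramethyl-1,3,2-dioxaborolan-2-yl)benzyl]tetrahydrofuran-3-yl]methanol F5. H2O2/NaOH in THF/H2O at 0 °C then gives the phenol, and the route is rejoined at 11.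

**Further compounds**

F1 | step 2 | racemic 4-(4-bromo-3-methoxyphenyl)-3-(methoxycarbonyl)butanoic acid | COc1cc(CC(C(=O)OC)CC(=O)O)ccc1Br
F2 | step 2 | 1-phenylethylammonium (R)-4-(4-bromo-3-methoxyphenyl)-3-(methoxycarbonyl)butanoate (the amine, a single enantiomer, is drawn without its configuration) | COc1cc(C[C@@H](C(=O)OC)CC(=O)[O-])ccc1Br.CC([NH3+])c1ccccc1
F3 | step 6 | (3S,4R)-4-(4-bromo-3-methoxybenzyl)-3-[(3,4-dimethoxyphenyl)(hydroxy)methyl]dihydrofuran-2(3H)-one (both carbinol epimers) | COc1cc(C[C@H]2COC(=O)[C@@H]2C(O)c3ccc(OC)c(OC)c3)ccc1Br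
F4 | step 6 | (2R,3R)-2-(4-bromo-3-methoxybenzyl)-3-[(3,4-dimethoxyphenyl)(hydroxy)methyl]butane-1,4-diol (both carbinol epimers) | COc1cc(C[C@@H](CO)[C@H](CO)C(O)c2ccc(OC)c(OC)c2)ccc1Br
F5 | step 7 | [(2S,3R,4R)-2-(3,4-dimethoxyphenyl)-4-[3-methoxy-4-(4,4,5,5-tetramethyl-1,3,2-dioxaborolan-2-yl)benzyl]tetrahydrofuran-3-yl]methanol | COc1cc(C[C@H]2CO[C@H](c3ccc(OC)c(OC)c3)[C@H]2CO)ccc1B4OC(C)(C)C(C)(C)O4
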